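Ring A is not made by a crowded aryl–oxygen coupling but grown on the ring B oxygen. Its ether carbon, flanked by two C–OH carbons, is C4 of a 3,5-dioxoheptanedioate, and C1, C3 and C5 become the three hydroxyl-bearing carbons. One intramolecular Claisen condensation (C6 onto the C1 ester carbonyl) forms the only new C–C bond, closes ring A and aromatises it with free hydroxyls. The precursor is the 4-aryloxy triketide diester carried by the methylated B-to-F pentamer, designed as a mixed diester: the methyl ester is the acceptor, while the tert-butyl ester stays on ring A and is later removed by acid with loss of CO2.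

Key step: step 11

Remarks. Rings are lettered A to F in the order of the target SMILES. Ar is the aryl group of pentamer phenol 10: 3,5-dimethoxy-4-[3,4,5-trimethoxy-2-[3,5-dimethoxy-4-[3,4,5-trimethoxy-2-(3,4,5-trimethoxyphenoxy)phenoxy]phenoxy]phenoxy]phenyl. Assumption: silyl enol ethers 13 and 14 form as mixtures of double-bond isomers and C4 of 16 is an enolisable, racemic centre; both features vanish in step 11, so neither is specified.

Step 1
Reactants: 1 4-bromo-2,6-dimethoxyphenol; 2 5-iodo-1,2,3-trimethoxybenzene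
Product: 3 5-bromo-1,3-dimethoxy-2-(3,4,5-trimethoxyphenoxy)benzene
Conditions: CuI (cat.), picolinic acid (cat.), K3PO4, DMSO, 85 °C, Ar
Reagents that add atoms: none
Why: Ullmann-type copper-catalysed diaryl ether synthesis in which the aryl iodide, used in excess, reacts much faster than any aryl bromide, while the picolinate-ligated copper phenoxide tolerates the two ortho methoxy groups.

Step 2
Reactants: 3 5-bromo-1,3-dimethoxy-2-(3,4,5-trimethoxyphenoxy)benzene
Product: 4 6-(4-bromo-2,6-dimethoxyphenoxy)-2,3,4-trimethoxybenzaldehyde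
Conditions: POCl3, DMF, 0 to 70 °C; then H2O
Reagents that add atoms: N,N-dimethylformamide, CN(C)C=O; water, O
Why: Vilsmeier–Haack formylation goes to the position of the trimethoxyphenoxy ring ortho to the ether oxygen (two equivalent sites, each ortho, ortho and para to three oxygen donors), whereas the brominated ring has only two donors and an ortho bromine at its free positions.

Step 3
Reactants: 4 6-(4-bromo-2,6-dimethoxyphenoxy)-2,3,4-trimethoxybenzaldehyde
Product: 6 6-(4-bromo-2,6-dimethoxyphenoxy)-2,3,4-trimethoxyphenol, via aryl formate 5 (not isolated)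
Conditions: mCPBA, CH2Cl2, 0 °C to rt; aq. NaHCO3 wash; then K2CO3 (cat.), MeOH, rt
Reagents that add atoms: 3-chloroperoxybenzoic acid, O=C(OO)c1cccc(Cl)c1
Why: Dakin-type Baeyer–Villiger oxidation in which the electron-rich 2,6-dioxygenated aryl group migrates in preference to hydrogen to give the formate, which is methanolysed to the phenol.

Step 4
Reactants: 6 6-(4-bromo-2,6-dimethoxyphenoxy)-2,3,4-trimethoxyphenol; 2 5-iodo-1,2,3-trimethoxybenzene
Product: 7 5-bromo-1,3-dimethoxy-2-[3,4,5-trimethoxy-2-(3,4,5-trimethoxyphenoxy)phenoxy]benzene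
Conditions: CuI (cat.), picolinic acid (cat.), K3PO4, DMSO, 85 °C, Ar
Reagents that add atoms: none
Why: Ullmann-type coupling of a hindered phenoxide with an unhindered aryl iodide, the iodide in excess again outcompeting the aryl bromide that 6 and 7 carry.

Step 5
Reactants: 7 5-bromo-1,3-dimethoxy-2-[3,4,5-trimethoxy-2-(3,4,5-trimethoxyphenoxy)phenoxy]benzene
Product: 8 5-iodo-1,3-dimethoxy-2-[3,4,5-trimethoxy-2-(3,4,5-trimethoxyphenoxy)phenoxy]benzene
Conditions: CuI (cat.), trans-N,N'-dimethylcyclohexane-1,2-diamine (cat.), NaI, 1,4-dioxane, 110 °C, Ar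
Reagents that add atoms: sodium iodide, [Na+].[I-]
Why: Copper-catalysed aromatic Finkelstein halogen exchange, driven by precipitation of NaBr from dioxane, turns the bromide into the iodide needed for a halogen-selective fragment union.

Step 6
Reactants: 6 6-(4-bromo-2,6-dimethoxyphenoxy)-2,3,4-trimethoxyphenol; 8 5-iodo-1,3-dimethoxy-2-[3,4,5-trimethoxy-2-(3,4,5-trimethoxyphenoxy)phenoxy]benzene
Product: 9 pentamer bromide ArBr (bromine on C1 of ring B)
Conditions: CuI (cat.), picolinic acid (cat.), K3PO4, DMSO, 85 °C, Ar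
Reagents that add atoms: none
Why: Ullmann-type coupling of the ring C phenoxide with the unhindered ring D iodide, which is expected to react well ahead of the ring B bromide present in 6 and in 9.

Step 7
Reactants: 9 pentamer bromide ArBr
Product: 10 pentamer phenol ArOH
Conditions: Pd2(dba)3 (cat.), tBuXPhos (cat.), KOH, 1,4-dioxane/H2O, 100 °C, Ar; then aq. HCl
Reagents that add atoms: potassium hydroxide, [K+].[OH-]
Why: Palladium-catalysed C–O coupling of an unhindered aryl bromide with hydroxide, where the bulky biaryl phosphine promotes Ar–OH reductive elimination and excess KOH keeps the product as phenoxide, away from diaryl ether formation.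

Step 8
Reactants: 10 pentamer phenol ArOH; 11 tert-butyl 4-chloro-3-oxobutanoate
Product: 12 tert-butyl 4-(ArO)-3-oxobutanoate
Conditions: NaH, THF/DMF, 0 °C to rt; then aq. NH4Cl
Reagents that add atoms: none
Why: Williamson ether synthesis in which two equivalents of NaH hold the chloro keto ester as its enolate, blocking self-condensation, while the unhindered ring B phenoxide displaces the primary chloride.

Step 9
Reactants: 12 tert-butyl 4-(ArO)-3-oxobutanoate
Product: 14 1-tert-butoxy-4-(ArO)-1,3-bis(trimethylsilyloxy)buta-1,3-diene, via mono(silyl enol ether) 13 (not isolated)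
Conditions: Me3SiCl, Et3N, toluene, rt; then LiN(iPr)2, THF, −78 °C, Me3SiCl, −78 to 0 °C
Reagents that add atoms: chlorotrimethylsilane, C[Si](C)(C)Cl
Why: Two-stage enol silylation to a 1,3-bis(silyloxy)-1,3-diene, in which Et3N/Me3SiCl traps the β-keto ester enol and LiN(iPr)2 then removes the γ-proton on the ArO-bearing carbon so that the dienolate is silylated on oxygen, the aryl methyl ethers being inert at −78 °C.

Step 10
Reactants: 14 1-tert-butoxy-4-(ArO)-1,3-bis(trimethylsilyloxy)buta-1,3-diene; 15 methyl 3-chloro-3-oxopropanoate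
Product: 16 7-tert-butyl 1-methyl 4-(ArO)-3,5-dioxoheptanedioate
Conditions: CH2Cl2, −78 to 20 °C; then aq. NH4Cl
Reagents that add atoms: none
Why: Mukaiyama-type vinylogous C-acylation in which the terminal, ArO-bearing carbon of the diene attacks the acid chloride and the silyl groups are lost to chloride and to aqueous work-up, so the aryloxy group is fixed at C4 by construction and no base is present to deprotonate the malonyl methylene.

Step 11
Reactants: 16 7-tert-butyl 1-methyl 4-(ArO)-3,5-dioxoheptanedioate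
Product: 17 tert-butyl 3-(ArO)-2,4,6-trihydroxybenzoate
Conditions: Mg(OMe)2, MeOH, 0 to 50 °C, Ar; then cold 0.5 M HCl
Reagents that add atoms: none
Why: Magnesium methoxide turns both β-dicarbonyl units into magnesium chelates, the C6 carbon of the keto tert-butyl ester enolate adds to the C1 methyl ester carbonyl, methoxide is expelled and the cyclic trione enolises irreversibly to the aromatic trihydroxybenzoate. This is an intramolecular Claisen (Dieckmann-type) condensation, closest to the known magnesium methoxide cyclisation of 3,5-dioxo and 3,5,7-trioxo esters to phloroglucinols. Ring A closes in a 6-exo-trig mode; no stereocentre is formed and the racemic centre at C4 disappears on aromatisation. The step needs C-acylation to win over O-acylation to a 4-hydroxy-2-pyranone: magnesium ties up the enolate oxygens, and lactone formation is reversible in methanolic methoxide whereas aromatisation is not. It also needs the methyl and not the tert-butyl ester to act as acceptor, which the bulk of the tert-butyl ester secures; closure from the other arm would give the same ring with a methyl ester. The ArO group sits on an sp3 carbon until the ring has formed, and every other C–O bond is an aryl ether inert to methoxide.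

Step 12
Reactants: 17 tert-butyl 3-(ArO)-2,4,6-trihydroxybenzoate
Product: 19 2-(ArO)benzene-1,3,5-triol, via trihydroxybenzoic acid 18 (not isolated)
Conditions: CF3CO2H, Et3SiH, CH2Cl2, 0 °C to rt, Ar; concentrate; then MeCN/H2O, 70 °C
Reagents that add atoms: none
Why: Acidolysis of the tert-butyl ester by alkyl–oxygen cleavage, the tert-butyl cation being reduced by Et3SiH before it can alkylate ring A, followed by protodecarboxylation of the electron-rich 2,4,6-trihydroxybenzoic acid through ipso protonation on warming in aqueous medium.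

Step 13
Reactants: 19 2-(ArO)benzene-1,3,5-triol
Product: 20 target CNP0114537.0
Conditions: BBr3, CH2Cl2, −78 °C to rt, Ar; then H2O, 0 °C
Reagents that add atoms: none
Why: Lewis-acid ether cleavage with BBr3, in which each aryl methyl ether is complexed at oxygen and demethylated by bromide attack at the methyl carbon, whereas the diaryl ether bonds offer no sp3 carbon and survive, and hydrolysis of the aryl borates under argon releases the sixteen hydroxyls.

Compound list
1 | 4-bromo-2,6-dimethoxyphenol | COc1cc(Br)cc(OC)c1O | starting material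
2 | 5-iodo-1,2,3-trimethoxybenzene | COc1cc(I)cc(OC)c1OC | starting material
3 | 5-bromo-1,3-dimethoxy-2-(3,4,5-trimethoxyphenoxy)benzene | Brc1cc(OC)c(Oc2cc(OC)c(OC)c(OC)c2)c(OC)c1 | intermediate
4 | 6-(4-bromo-2,6-dimethoxyphenoxy)-2,3,4-trimethoxybenzaldehyde | Brc1cc(OC)c(Oc2cc(OC)c(OC)c(OC)c2C=O)c(OC)c1 | intermediate
5 | 6-(4-bromo-2,6-dimethoxyphenoxy)-2,3,4-trimethoxyphenyl formate | Brc1cc(OC)c(Oc2cc(OC)c(OC)c(OC)c2OC=O)c(OC)c1 | intermediate (not isolated)
6 | 6-(4-bromo-2,6-dimethoxyphenoxy)-2,3,4-trimethoxyphenol | Brc1cc(OC)c(Oc2cc(OC)c(OC)c(OC)c2O)c(OC)c1 | intermediate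
7 | 5-bromo-1,3-dimethoxy-2-[3,4,5-trimethoxy-2-(3,4,5-trimethoxyphenoxy)phenoxy]benzene | Brc1cc(OC)c(Oc2cc(OC)c(OC)c(OC)c2Oc2cc(OC)c(OC)c(OC)c2)c(OC)c1 | intermediate
8 | 5-iodo-1,3-dimethoxy-2-[3,4,5-trimethoxy-2-(3,4,5-trimethoxyphenoxy)phenoxy]benzene | Ic1cc(OC)c(Oc2cc(OC)c(OC)c(OC)c2Oc2cc(OC)c(OC)c(OC)c2)c(OC)c1 | intermediate
9 | pentamer bromide ArBr: 5-bromo-1,3-dimethoxy-2-[3,4,5-trimethoxy-2-[3,5-dimethoxy-4-[3,4,5-trimethoxy-2-(3,4,5-trimethoxyphenoxy)phenoxy]phenoxy]phenoxy]benzene | Brc1cc(OC)c(Oc2cc(OC)c(OC)c(OC)c2Oc2cc(OC)c(Oc3cc(OC)c(OC)c(OC)c3Oc3cc(OC)c(OC)c(OC)c3)c(OC)c2)c(OC)c1 | intermediate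
10 | pentamer phenol ArOH: 3,5-dimethoxy-4-[3,4,5-trimethoxy-2-[3,5-dimethoxy-4-[3,4,5-trimethoxy-2-(3,4,5-trimethoxyphenoxy)phenoxy]phenoxy]phenoxy]phenol | Oc1cc(OC)c(Oc2cc(OC)c(OC)c(OC)c2Oc2cc(OC)c(Oc3cc(OC)c(OC)c(OC)c3Oc3cc(OC)c(OC)c(OC)c3)c(OC)c2)c(OC)c1 | intermediate
11 | tert-butyl 4-chloro-3-oxobutanoate | CC(C)(C)OC(=O)CC(=O)CCl | starting material
12 | tert-butyl 4-(ArO)-3-oxobutanoate | CC(C)(C)OC(=O)CC(=O)COc1cc(OC)c(Oc2cc(OC)c(OC)c(OC)c2Oc2cc(OC)c(Oc3cc(OC)c(OC)c(OC)c3Oc3cc(OC)c(OC)c(OC)c3)c(OC)c2)c(OC)c1 | intermediate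
13 | tert-butyl 4-(ArO)-3-(trimethylsilyloxy)but-2-enoate (double-bond isomers) | CC(C)(C)OC(=O)C=C(O[Si](C)(C)C)COc1cc(OC)c(Oc2cc(OC)c(OC)c(OC)c2Oc2cc(OC)c(Oc3cc(OC)c(OC)c(OC)c3Oc3cc(OC)c(OC)c(OC)c3)c(OC)c2)c(OC)c1 | intermediate (not isolated)
14 | 1-tert-butoxy-4-(ArO)-1,3-bis(trimethylsilyloxy)buta-1,3-diene (double-bond isomers) | CC(C)(C)OC(O[Si](C)(C)C)=CC(O[Si](C)(C)C)=COc1cc(OC)c(Oc2cc(OC)c(OC)c(OC)c2Oc2cc(OC)c(Oc3cc(OC)c(OC)c(OC)c3Oc3cc(OC)c(OC)c(OC)c3)c(OC)c2)c(OC)c1 | intermediate
15 | methyl 3-chloro-3-oxopropanoate (methyl malonyl chloride) | COC(=O)CC(Cl)=O | starting material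
16 | 7-tert-butyl 1-methyl 4-(ArO)-3,5-dioxoheptanedioate (racemic at C4) | COC(=O)CC(=O)C(Oc1cc(OC)c(Oc2cc(OC)c(OC)c(OC)c2Oc2cc(OC)c(Oc3cc(OC)c(OC)c(OC)c3Oc3cc(OC)c(OC)c(OC)c3)c(OC)c2)c(OC)c1)C(=O)CC(=O)OC(C)(C)C | intermediate
17 | tert-butyl 3-(ArO)-2,4,6-trihydroxybenzoate | CC(C)(C)OC(=O)c1c(O)cc(O)c(Oc2cc(OC)c(Oc3cc(OC)c(OC)c(OC)c3Oc3cc(OC)c(Oc4cc(OC)c(OC)c(OC)c4Oc4cc(OC)c(OC)c(OC)c4)c(OC)c3)c(OC)c2)c1O | intermediate
18 | 3-(ArO)-2,4,6-trihydroxybenzoic acid | OC(=O)c1c(O)cc(O)c(Oc2cc(OC)c(Oc3cc(OC)c(OC)c(OC)c3Oc3cc(OC)c(Oc4cc(OC)c(OC)c(OC)c4Oc4cc(OC)c(OC)c(OC)c4)c(OC)c3)c(OC)c2)c1O | intermediate (not isolated)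
19 | 2-(ArO)benzene-1,3,5-triol | Oc1cc(O)c(Oc2cc(OC)c(Oc3cc(OC)c(OC)c(OC)c3Oc3cc(OC)c(Oc4cc(OC)c(OC)c(OC)c4Oc4cc(OC)c(OC)c(OC)c4)c(OC)c3)c(OC)c2)c(O)c1 | intermediate
20 | 2-[3,5-dihydroxy-4-[3,4,5-trihydroxy-2-[3,5-dihydroxy-4-[3,4,5-trihydroxy-2-(3,4,5-trihydroxyphenoxy)phenoxy]phenoxy]phenoxy]phenoxy]benzene-1,3,5-triol | Oc1cc(O)c(Oc2cc(O)c(Oc3cc(O)c(O)c(O)c3Oc3cc(O)c(Oc4cc(O)c(O)c(O)c4Oc4cc(O)c(O)c(O)c4)c(O)c3)c(O)c2)c(O)c1 | target

Total step count: 13. Longest linear sequence: 13 steps (steps 1 to 13; phenol 6 enters twice, in steps 4 and 6).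

Steps most likely to fail

Step 11. Ring closure through oxygen (lactonisation to a pyranone) could outrun C-acylation, or methoxide could cleave the 1,3-diketone by retro-Claisen fragmentation before the ring forms. The fallback attaches ring A ready-made. It sets out from pentamer phenol 10, which would be coupled with commercial 2-iodo-1,3,5-trimethoxybenzene under forcing Ullmann conditions (CuI, picolinic acid, K3PO4, DMSO, 110 °C) to give the hexadecamethyl ether of the target F1. Cleavage of all sixteen methyl ethers with BBr3 in CH2Cl2 under argon would then come back to the route at target 20.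

Step 10. Acylation at the internal carbon or at oxygen of the hindered diene, protodesilylation back to 12, or loss of the acid chloride as a ketene could erode the step. The fallback makes the C4–O bond on a finished chain by carbenoid O–H insertion and sets out from 10. tert-Butyl acetoacetate would be silylated in two stages, as in step 9, to 1-tert-butoxy-1,3-bis(trimethylsilyloxy)buta-1,3-diene F2. Acylation with 15 would give 7-tert-butyl 1-methyl 3,5-dioxoheptanedioate F3. Diazo transfer (4-acetamidobenzenesulfonyl azide, Et3N, MeCN) at the most acidic methylene, C4 between the two ketones, would give 7-tert-butyl 1-methyl 4-diazo-3,5-dioxoheptanedioate F4. Insertion of its rhodium carbenoid into the O–H bond of 10 (Rh2(OAc)4 cat., CH2Cl2, 40 °C) would come back at 16.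

Step 13. Cleavage of thirteen ethers may stop short when partly borylated material precipitates, and the pyrogallol rings may oxidise in air during isolation of the free polyphenol. The fallback isolates through a derivative and sets out from 19. Demethylation with AlCl3 and ethanethiol in CH2Cl2 would be followed by direct peracetylation of the crude product (Ac2O, pyridine) to the hexadecaacetate of the target F5. F5 can be chromatographed on silica and checked for residual methoxy groups. Acid-catalysed methanolysis (HCl from acetyl chloride in MeOH, argon) would come back at 20.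

Further compounds
F1 | step 11 | hexadecamethyl ether of the target, 2-(ArO)-1,3,5-trimethoxybenzene | COc1cc(OC)c(Oc2cc(OC)c(Oc3cc(OC)c(OC)c(OC)c3Oc3cc(OC)c(Oc4cc(OC)c(OC)c(OC)c4Oc4cc(OC)c(OC)c(OC)c4)c(OC)c3)c(OC)c2)c(OC)c1
F2 | step 10 | 1-tert-butoxy-1,3-bis(trimethylsilyloxy)buta-1,3-diene | CC(C)(C)OC(O[Si](C)(C)C)=CC(=C)O[Si](C)(C)C
F3 | step 10 | 7-tert-butyl 1-methyl 3,5-dioxoheptanedioate | COC(=O)CC(=O)CC(=O)CC(=O)OC(C)(C)C
F4 | step 10 | 7-tert-butyl 1-methyl 4-diazo-3,5-dioxoheptanedioate | COC(=O)CC(=O)C(=[N+]=[N-])C(=O)CC(=O)OC(C)(C)C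
F5 | step 13 | hexadecaacetate of the target | CC(=O)Oc1cc(OC(C)=O)c(Oc2cc(OC(C)=O)c(Oc3cc(OC(C)=O)c(OC(C)=O)c(OC(C)=O)c3Oc3cc(OC(C)=O)c(Oc4cc(OC(C)=O)c(OC(C)=O)c(OC(C)=O)c4Oc4cc(OC(C)=O)c(OC(C)=O)c(OC(C)=O)c4)c(OC(C)=O)c3)c(OC(C)=O)c2)c(OC(C)=O)c1
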